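(The readings were computed on assumed constants.)

In a one-step world, J + G <-> X + D, concentrations cancel from the equilibrium constant at one equivalent of G, so the plateau, as a fraction of the J charged, does not depend on the charge.

| setting | north-west | north | flask |
|---|---|---|---|
| J | 10 mM | 5 mM | 10 mM |
| G | 1 equiv | 1 equiv | 1.00 equiv |
| remark | the very flask that is asked about, followed so far | run made earlier |  |
| time |  |  | 8.0 min |

| run | time / min | X / % |
|---|---|---|
| north-west | 1.00 | 54.0 |
| north-west | 3.00 | 69.1 |
| north-west | 5.00 | 69.5 |
| north-west | 8.00 | 69.8 |
| north | 0.417 | 23.8 |
| north | 1.00 | 38.1 |
| north | 2.50 | 57.7 |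
| north | 6.00 | 63.2 |

(readings scatter by 1 percentage point)

- maple: at 8.0 min take out 90% of the D then present, then wait 4.0 min
- alder: at 8.0 min add G, 100% of the amount charged, then wait 4.0 min
- cedar: change nothing and wait 4.0 min more
- elm: at 8.0 min add J, 50.0% of the amount charged, then wait 4.0 min

- X is meant together with its Q
- solid, in amounts per volume of the solution: Q
- the volume of additions can be left aside
- what was read earlier has a scatter of 1 percentage point, one standard deviation
- what may be going on: Q <-> X; J + G <-> X + D

1. X, in percent of the J first charged, at 8.0 min
2. the option that brings most further X ("none" if no option brings more than 2 percentage points) (maple / alder / cedar / elm / none)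
3. X present, in percent of the J first charged, after alder
4. X present, in percent of the J first charged, after cedar

So I turned the question round. For the north-west flask to be free of crystals, its plateau had to match the north one within the scatter of 1 percentage point, but the last readings, 69.8% and 63.2%, stood 6.6 points apart.

I took the north run as the one-step equilibrium, which gave a constant of 2.95. Multiplying that by the charge and the squared unreacted fraction, then dividing by the converted fraction, on the north-west plateau gave 3.85 mM for the ceiling, the most dissolved X that stands beside crystals, its solubility. The north plateau carried to this charge meant 6.32 mM dissolved, 1.64 times the ceiling, while the north flask's own 3.16 mM lay under it.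

With crystals present, dissolved X stands at the ceiling, so D over J left times G left, in fractions of the charge, keeps its north-west value, where D equals X, 7.65. Solving that quadratic, I got 89.4% for alder, 83.6% for elm and 83.5% for maple.

The forecast said 69.6% now, alder best at 89% (86.5% to 91%) and 69.7% for cedar, on the ground that “Relaxation is fast, so all reach equilibrium within 4 min”.

The flask gave 70.3%; alder won with 89.8%, and cedar stayed at 70.3%.

    Q ⇌ X, rate k1*(cs1 - [X]) while solid is left; crystals form when [X] > cs1 (solubility = 4.00 mM, k = 0.440 s⁻¹)
    J + G ⇌ X + D (K = 3.20, k = 2.20 M⁻¹ s⁻¹)

Relaxation of J + G with dissolved X + D took 0.560 min at 8.00 min, short against 8.0 min, and the backward rate then stood at 99.8% of the forward one. The ceiling left 31.3% of the charge as crystals on the last reading, and the flask held Q at 30.3%. A further flask with 4.0 mM of J reckoned to 2.53 mM dissolved, under the ceiling, and it stood at X 63.7% with Q 0%.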